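# Proposed synthesis of CNP0260919.4 by a maleimide [5+2] photocycloaddition

**Conventions.** Target locants are used on every intermediate: pyrrolidine N4–C3–C2–C1–C9a; azepane N4–C5–C6–C7–C8–C9–C9a; cyclopentane C9a–C9–C10–C11–C12; fused lactone C11–O–C14(=O)–C13–C12; side lactone C18–C19–C20–C21(=O)–O on C3. "Top face" is the face of the cyclopentane that carries the fused lactone; "bottom face" is the opposite, convex face.

**Compound key.**
- Core branch: 1 bicyclic lactone (starting material); 2 its potassium enolate; 3 C13 alcohol; 4 C13 silyl ether; 5 its lithium enolate; 6 C13-methylated lactone; 7 epoxide; 8 hydroxy selenide; 9 selenoxide; 10 allylic alcohol; 11 enone; 12 lithium enolate; 13 alkenyl triflate.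
- Side-chain branch: 14 N-Boc-L-homoserine lactone (starting material); 15 lactol; 16 ethyl 2-(bromomethyl)acrylate (starting material); 17 allylzinc bromide; 18 hydroxy ester; 19 methylene lactone; 20 methyl lactone alcohol; 21 iodide; 22 alkylzinc iodide.
- After union: 23 coupled N-Boc amine; 24 ammonium salt; 25 maleic anhydride (starting material); 26 maleamic acid; 27 maleimide; 28 azepine-5,8-dione; 29 saturated dione; 30 dithiolane; 31 thiolactam; 32 silyl-protected amine; 33 target.

## Analysis of the target

Compound 33 is a tetracyclic amine in which a pyrrolidine and an azepane share N4 and the fully substituted carbon C9a. C9a is also the spiro atom of a cyclopentane (C9a–C9–C10–C11–C12) that carries a cis-fused γ-lactone on C11–C12; a second γ-lactone hangs from C3. There are nine stereocentres: C3, C18 and C20 on the appendage (all S; N and O syn, lactone 2,4-cis) and C9 (R), C9a (R), C10 (S), C11 (R), C12 (S) and C13 (S) on the core, five of them contiguous around the cyclopentane. The lactone oxygen on C11 and C13 on C12 lie on the top face, whereas N4 on C9a, C8 on C9 and the ethyl group on C10 all lie on the bottom face. At C13 the hydroxyl is endo, pointing toward C9a, and the methyl is exo. The sensitive groups are the two lactones (one with a tertiary α-hydroxyl), the base-labile C20 centre and the tertiary amine, so strong hydride or hydroxide cannot be used late. The difficulty is the aza-quaternary centre C9a, flanked by two stereocentres and common to three rings, with N4 and C8 to be placed cis to each other, anti to the lactone and next to the ethyl group. The strategy rests on exactly this feature: N4 on C9a and C8 on C9, cis on adjacent carbons shared by the pyrrolidine and the azepane, is the pattern left when the alkene C9a=C9 is inserted into an N–C(O) bond of a maleimide.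

## Retrosynthetic reasoning

**33 to 32 (O–Si bond at C13).** The tertiary hydroxyl is carried as a bulky silyl ether and released last. A free hydroxyl on the concave face could hydrogen-bond an imide carbonyl and pull it to the wrong face in the photochemical step, and it would be exposed during thionation. The silyl ether removes both problems and adds a steric shield directly over C9a.

**32 to 28 (C5=O, C8=O and C6=C7 removed).** The amine 32 is traced back to the azepine-5,8-dione 28 by functional-group changes only. Two lactones must survive, so the carbonyl removals are routed through sulfur: saturation of C6=C7 (29), a dithioacetal at the ketone C8 (30), a thiolactam at C5 (31), and one reductive desulfurisation for both.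

**28 to 27 (N4–C9a and C8–C9, the key disconnection).** Cutting these two bonds returns the maleimide 27, in which C9a=C9 is a trisubstituted cyclopentene tethered to the imide nitrogen through C1–C2–C3. This is the place to cut because the two bonds close both nitrogen rings and create C9a and C9 together, while the other seven stereocentres are already present in 27. The forward reaction has to add the imide N–C(O) bond across the alkene on the bottom face.

**27 to 24 and 25 (imide C–N bonds).** The maleimide is made from the primary ammonium salt 24 and the anhydride 25. The amine is handled as a salt because the free base sits β to the side-lactone oxygen and could undergo O-to-N acyl transfer.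

**23 to 13 and 21 (C9a–C1).** An sp2–sp3 cross-coupling between the alkenyl triflate 13 and the organozinc 22 derived from iodide 21 divides the molecule into a core with four stereocentres and a side chain with three. Each half is then made independently from an enantiopure starting material, and the absolute configurations of the two halves are not left to mutual induction.

**13 to 11 (C10–ethyl bond and enol O–S bond).** Conjugate addition of an ethyl group to the enone 11 sets C10 anti to the C11 oxygen and produces the C9a enolate regiospecifically toward C9. Capturing it as the triflate is the only way to guarantee the C9a=C9 position; a C9a ketone could also enolise toward C12 and expel the lactone carboxylate.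

**11 to 6 (1,3-oxygen transposition).** The enone comes from the alkene 6 through the epoxide 7 and the allylic alcohol 10, which moves the unsaturation from C9a=C9 to C9=C10 and places oxygen on C9a.

**6 to 1 (C13–O and C13–CH3 bonds).** Both substituents on C13 are introduced by enolate chemistry on the rigid cis-fused lactone 1. The order is oxygen first (3, 4) and carbon second (6), so that the methyl group enters from the convex face and the oxygen ends up endo, as in the target. Lactone 1 is chosen because it is enantiopure, already holds C11 and C12 in the right absolute sense, and has its alkene at C9a=C9. A shorter-looking entry through an achiral cyclopentenone with enolate ethylation and an intramolecular carbonyl-ene lactonisation was set aside: nothing in it fixes C10 against the remote C3 centre, and the ene step has two competing sets of allylic hydrogens.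

**21 to 14 and 16 (C18–C19 bond; C20–H bond).** The side chain takes C3 from the lactone 14. The aldehyde is used in its masked lactol form 15, which is allylated with the acrylate 16 to form C18–C19 and the lactone (19). Hydrogenation sets C20 (20), and the primary alcohol becomes the iodide 21.

## Alternatives that were turned down

**Alternative 1: Ireland–Claisen ring contraction.** The disconnection is C9–C10. The nine-membered allylic lactone A1, whose carbonyl is C8 and whose α-methylene is C9, would be enolised and O-silylated with an amide base and a silyl chloride. A [3,3] shift inside the ring would then form C9–C10 and give the cis-2-vinylcyclopentanecarboxylic acid A2, with the carboxyl (C8) on C9 and a vinyl group (the future ethyl) on C10.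
- For it: the rearrangement is thermal and ring-constrained, so the cis relation of C8 and the C10 substituent is fixed with more certainty than any facial selectivity in a photoreaction. On this point it is stronger than the chosen route.
- Against it: A1 already contains the spiro-pyrrolidine and C9a, so the hardest centre has to be made earlier by other means, and a nine-membered lactone must be closed on a crowded scaffold. After A2 the azepane is still missing: three carbons must be added to C8, the nitrogen deprotected and the ring closed, and the vinyl group reduced.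
- Comparison: the chosen route gives up some certainty at C9 but forms C9a, C9 and both nitrogen rings in one step, and needs only reductions afterwards.

**Alternative 2: aza-Piancatelli spirocyclisation.** The disconnection is N4–C9a and C9a–C12. A lanthanide triflate would ionise the furylcarbinol A3, the tethered N-benzyloxyamine would attack the furan carbon that becomes C9a, and conrotatory closure of the opened cation would give the 1-azaspiro[4.4]nonenone A4.
- For it: the spiro centre and the carbocycle arise from a flat, easily assembled furan, and the trans relation between N4 and the C12 substituent is stereospecific. On the C9a/C12 relationship it is as strong as or stronger than the chosen route.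
- Against it: the absolute sense of the closure must be induced by stereocentres outside the reacting array. A4 still lacks C9, C10 and C11 as stereocentres, the azepane and the fused lactone. The C8 chain would have to be added to C9 cis to nitrogen beside a quaternary centre, C10 set by protonation, the ketone reduced cis to C12, the N–O bond cleaved and the acetonide turned into the lactone.
- Comparison: the chosen route enters its key step with all other stereocentres in place and leaves only functional-group removals after it.

**Alternative 3: biomimetic oxidative 1,2-shift.** The disconnection is C9a–C12, traced back to a C1–C12 bond in a cyclohexane-fused skeleton. Oxidation of the C1=C9a enamine A5 at C1 would create iminium character at C9a; migration of C12 from C1 to C9a would contract the six-membered ring and give the C1-oxo compound A6.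
- For it: the step mirrors a plausible biogenesis and sets C9a by a suprafacial shift with retention at C12. In redox and atom economy at the key step it is stronger than the chosen route.
- Against it: A5 is itself a pentacyclic alkaloid-like structure carrying the C13 hydroxyl, so its synthesis is a full project before the key step. The oxidant's face of attack decides C9a; over-oxidation and cleavage of the enamine compete with migration; and the C1 ketone of A6 must afterwards be removed in the presence of two lactones.
- Comparison: the chosen route reaches its key-step precursor in ten linear steps from purchasable materials.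

Key step: step 15

## Route

Assumption: lactone 1 is taken as the purchasable (1R,5S) enantiomer and lactone 14 as the purchasable (S) enantiomer.

**Core branch (steps 1–7)**

Step 1
Reactants: 1 (1R,5S)-2-oxabicyclo[3.3.0]oct-6-en-3-one
Product: 3 (1R,4R,5R)-4-hydroxy-2-oxabicyclo[3.3.0]oct-6-en-3-one (C13 hydroxyl on the convex face), via potassium enolate 2 (not isolated)
Conditions: KN(SiMe3)2, THF, −78 °C; then 2-(phenylsulfonyl)-3-phenyloxaziridine, −78 °C; aq NH4Cl
Reagents that add atoms: 2-(phenylsulfonyl)-3-phenyloxaziridine, O=S(=O)(c1ccccc1)N1OC1c1ccccc1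
Why: Enolate α-hydroxylation with an N-sulfonyloxaziridine (Davis oxidation); the oxidant approaches the convex face of the cis-fused bicycle, and because C13 is re-enolised in step 3 only clean mono-oxygenation matters here.

Step 2
Reactants: 3 (1R,4R,5R)-4-hydroxy-2-oxabicyclo[3.3.0]oct-6-en-3-one
Product: 4 (1R,4R,5S)-4-(tert-butyldimethylsilyloxy)-2-oxabicyclo[3.3.0]oct-6-en-3-one
Conditions: t-BuMe2SiCl, imidazole, DMF, rt
Reagents that add atoms: tert-butyldimethylsilyl chloride, CC(C)(C)[Si](C)(C)Cl
Why: Standard silyl ether formation on a secondary α-hydroxy lactone; the group is chosen to survive every later step and to carry no arene into the photoreaction.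

Step 3
Reactants: 4 (1R,4R,5S)-4-(tert-butyldimethylsilyloxy)-2-oxabicyclo[3.3.0]oct-6-en-3-one
Product: 6 (1R,4S,5S)-4-(tert-butyldimethylsilyloxy)-4-methyl-2-oxabicyclo[3.3.0]oct-6-en-3-one (methyl exo; silyloxy endo), via lithium enolate 5 (not isolated)
Conditions: LiN(iPr)2, THF, −78 °C; MeI, DMPU, −78 → −40 °C
Reagents that add atoms: iodomethane, CI
Why: Lactone enolate alkylation; the planar α-silyloxy enolate is methylated from the convex face of the bicycle, which places methyl exo and the oxygen endo and so sets C13 as in the target.

Step 4
Reactants: 6 (1R,4S,5S)-4-(tert-butyldimethylsilyloxy)-4-methyl-2-oxabicyclo[3.3.0]oct-6-en-3-one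
Product: 7 C9a–C9 epoxide of 6 with the oxirane on the bottom face (anti to the lactone ring)
Conditions: m-CPBA, NaHCO3, CH2Cl2, 0 °C → rt
Reagents that add atoms: 3-chloroperbenzoic acid, OOC(=O)c1cccc(Cl)c1
Why: Peracid (Prilezhaev) epoxidation from the convex face of the cis-fused bicycle, reinforced by the endo silyloxy group over C9a; the configuration of the epoxide is later erased.

Step 5
Reactants: 7 C9a–C9 epoxide (oxirane on the bottom face)
Product: 10 allylic alcohol with C9a hydroxyl on the bottom face and a C9=C10 double bond, via hydroxy selenide 8 (not isolated), via selenoxide 9 (not isolated)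
Conditions: (PhSe)2, NaBH4, EtOH, rt → 60 °C; then THF, 30% H2O2, pyridine, 0 °C → rt
Reagents that add atoms: none
Why: Epoxide-to-allylic-alcohol transposition by selenolate opening and selenoxide syn-elimination; the selenolate should attack C9, the carbon remote from the ring fusion and from the C13 substituents, and the selenoxide eliminates away from the carbinol carbon toward C10.

Step 6
Reactants: 10 allylic alcohol (C9a hydroxyl; C9=C10)
Product: 11 enone with C9a ketone and C9=C10 double bond on the cis-fused lactone (C13 methyl exo; silyloxy endo)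
Conditions: Dess–Martin periodinane, NaHCO3, CH2Cl2, 0 °C → rt
Reagents that add atoms: none
Why: Neutral hypervalent-iodine oxidation of a secondary allylic alcohol; buffered conditions avoid base-induced loss of the γ-acyloxy group of the product.

Step 7
Reactants: 11 enone (C9a ketone; C9=C10)
Product: 13 alkenyl triflate with C9a–OTf and C9a=C9 double bond and the C10 ethyl group trans to the C11 oxygen, via lithium enolate 12 (not isolated)
Conditions: Et2CuLi (from EtLi and CuI), Et2O/THF, −78 °C; then N-(5-chloropyridin-2-yl)-N-(trifluoromethylsulfonyl)trifluoromethanesulfonamide, −78 → −30 °C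
Reagents that add atoms: ethyllithium (as lithium diethylcuprate), CC[Li]; N-(5-chloropyridin-2-yl)-N-(trifluoromethylsulfonyl)trifluoromethanesulfonamide, O=S(=O)(N(c1ccc(Cl)cn1)S(=O)(=O)C(F)(F)F)C(F)(F)F
Why: Organocuprate 1,4-addition with in-situ enolate O-sulfonylation; ethyl is delivered to C10 on the convex face, anti to the C11 oxygen, which sets C10, and the enolate is captured as formed toward C9, fixing the C9a=C9 position before it can equilibrate to the C12 enolate and expel the lactone carboxylate.

**Side-chain branch (steps 8–11)**

Step 8
Reactants: 14 tert-butyl N-[(3S)-2-oxooxolan-3-yl]carbamate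
Product: 15 tert-butyl N-[(3S)-2-hydroxyoxolan-3-yl]carbamate (lactol; anomer mixture)
Conditions: iBu2AlH, CH2Cl2, −78 °C; MeOH then H2O
Reagents that add atoms: none
Why: Partial reduction of a lactone to the lactol at low temperature; the lactol is a configurationally stable, masked form of the α-amino aldehyde.

Step 9
Reactants: 15 tert-butyl N-[(3S)-2-hydroxyoxolan-3-yl]carbamate; 16 ethyl 2-(bromomethyl)prop-2-enoate
Product: 19 tert-butyl N-[(1S)-3-hydroxy-1-[(2S)-4-methylidene-5-oxooxolan-2-yl]propyl]carbamate, via allylzinc bromide 17 (not isolated), via hydroxy ester 18 (not isolated)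
Conditions: Zn dust, THF/saturated aq NH4Cl, rt; then TsOH·H2O (cat.), CH2Cl2, rt
Reagents that add atoms: none
Why: Barbier-type allylation of the aldehyde in equilibrium with the lactol, followed by acid-promoted lactonisation; a Cram-chelate arrangement of the carbonyl oxygen and the carbamate on zinc should favour the syn (C3 S, C18 S) adduct, the anti lactone is removed by chromatography, and only the C18 hydroxyl can close a five-membered lactone.

Step 10
Reactants: 19 tert-butyl N-[(1S)-3-hydroxy-1-[(2S)-4-methylidene-5-oxooxolan-2-yl]propyl]carbamate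
Product: 20 tert-butyl N-[(1S)-3-hydroxy-1-[(2S,4S)-4-methyl-5-oxooxolan-2-yl]propyl]carbamate
Conditions: H2 (1 atm), Pd/C, EtOAc, rt
Reagents that add atoms: none
Why: Heterogeneous hydrogenation adds hydrogen to the exocyclic alkene from the face opposite the C18 substituent, giving the 2,4-cis lactone and setting C20.

Step 11
Reactants: 20 tert-butyl N-[(1S)-3-hydroxy-1-[(2S,4S)-4-methyl-5-oxooxolan-2-yl]propyl]carbamate
Product: 21 tert-butyl N-[(1S)-3-iodo-1-[(2S,4S)-4-methyl-5-oxooxolan-2-yl]propyl]carbamate
Conditions: I2, PPh3, imidazole, CH2Cl2, 0 °C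
Reagents that add atoms: iodine, I-I
Why: Appel-type conversion of the primary alcohol into the iodide under neutral conditions at low temperature, which leaves the carbamate, the lactone and all stereocentres untouched.

**Union and endgame (steps 12–20)**

Step 12
Reactants: 21 tert-butyl N-[(1S)-3-iodo-1-[(2S,4S)-4-methyl-5-oxooxolan-2-yl]propyl]carbamate; 13 alkenyl triflate
Product: 23 N-Boc amine in which C9a of the cyclopentene lactone carries the (3S)-3-(Boc-amino)-3-[(2S,4S)-4-methyl-5-oxooxolan-2-yl]propyl chain, via alkylzinc iodide 22 (not isolated)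
Conditions: Zn dust (activated with Me3SiCl and 1,2-dibromoethane), DMF, rt; then 13, Pd2(dba)3, SPhos, DMF/THF, rt → 40 °C
Reagents that add atoms: none
Why: Negishi sp3–sp2 coupling; zinc inserts into the primary C–I bond with the carbamate and lactone tolerated, the alkylzinc iodide transmetalates to the alkenylpalladium triflate, and the bulky biarylphosphine favours reductive elimination over β-hydride loss, with no stereocentre involved.

Step 13
Reactants: 23 N-Boc amine
Product: 24 primary ammonium trifluoroacetate (C3–NH3+)
Conditions: CF3CO2H, CH2Cl2, 0 °C; evaporate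
Reagents that add atoms: trifluoroacetic acid, OC(=O)C(F)(F)F
Why: Acidolysis of the tert-butyl carbamate; the amine is kept protonated because as a free base it could attack the adjacent lactone, and the low temperature spares the trisubstituted alkene and the hindered tertiary silyl ether.

Step 14
Reactants: 24 primary ammonium trifluoroacetate; 25 maleic anhydride
Product: 27 N-substituted maleimide (C3–N imide; C9a=C9 cyclopentene; C13 silyl ether), via maleamic acid 26 (not isolated)
Conditions: iPr2NEt, CH2Cl2, 0 °C → rt; then (Me3Si)2NH, ZnBr2, MeCN, 80 °C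
Reagents that add atoms: none
Why: N-acylation by the anhydride as the amine is liberated, then Lewis-acid/silazane cyclodehydration of the maleamic acid (two-stage maleimide synthesis); acylation by the anhydride is much faster than intramolecular aminolysis of the lactone.

Step 15
Reactants: 27 N-substituted maleimide
Product: 28 tetracyclic azepine-5,8-dione (C6=C7; N4–C9a and C8–C9 on the bottom face; C13 silyl ether)
Conditions: hν (medium-pressure Hg lamp, Pyrex filter, λ > 290 nm), degassed MeCN, high dilution, rt, no sensitiser
Reagents that add atoms: none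
Why: Direct excitation of the N-alkylmaleimide leads to addition of its N4–C8 acyl bond across C9a=C9 and collapse of the strained adduct, so that the two alkene carbons end up between N4 and C8; this is the intramolecular maleimide–alkene [5+2] photocycloaddition known to give fused azepine-5,8-diones from N-alkenylmaleimides. The pyrrolidine closes through the C1–C2–C3 tether in a 5-exo sense, N4 bonding to the substituted alkene carbon C9a, and the azepine arises by two-atom enlargement of the imide ring, C8 bonding to C9. Both bonds form on one alkene face, which makes N4 and C8 cis. C9a is controlled by the face on which the imide approaches: the top face is closed by the lactone ring and by the endo silyloxy group on C13, which sits over C9a, whereas the bottom face carries only the freely rotating ethyl group on C10; C9 then follows from C9a through the suprafacial delivery. The silyl ether also removes the hydroxyl hydrogen bond that could steer an imide carbonyl to the top face. Selectivity for [5+2] over triplet [2+2] addition at C6=C7 is secured by unsensitised irradiation at high dilution and by the three-atom tether, and N4 goes to C9a and not C9 because that closes a five- and not a six-membered ring. Irradiation is stopped short of full conversion because the ene-dione product also absorbs.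

Step 16
Reactants: 28 tetracyclic azepine-5,8-dione
Product: 29 saturated azepane-5,8-dione (C6–C7 single bond)
Conditions: H2 (1 atm), Pd/C, EtOAc, rt
Reagents that add atoms: none
Why: Catalytic hydrogenation of the electron-poor, unhindered C6=C7 bond of the ene-dione; no other reducible group is present.

Step 17
Reactants: 29 saturated azepane-5,8-dione
Product: 30 C8 1,3-dithiolane of the keto-lactam
Conditions: HS(CH2)2SH, BF3·OEt2, CH2Cl2, 0 °C → rt
Reagents that add atoms: ethane-1,2-dithiol, SCCS
Why: Lewis-acid dithioacetalisation of the only ketone, the lactam and lactone carbonyls being unreactive; a short reaction at low temperature limits enolisation toward C9.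

Step 18
Reactants: 30 C8 1,3-dithiolane
Product: 31 C5 thiolactam
Conditions: Lawesson's reagent, toluene, 80 °C
Reagents that add atoms: Lawesson's reagent, COc1ccc(cc1)P1(=S)SP(=S)(S1)c1ccc(OC)cc1
Why: Thionation with Lawesson's reagent is faster for a tertiary lactam than for γ-lactones at this temperature, so only C5 is converted.

Step 19
Reactants: 31 C5 thiolactam
Product: 32 C13 tert-butyldimethylsilyl ether of the target amine
Conditions: Raney nickel (W-2, washed to neutrality), EtOH/THF, rt → 50 °C
Reagents that add atoms: none
Why: Raney-nickel desulfurisation (Mozingo-type) reduces the thiolactam to the amine methylene and the dithiolane to a methylene in one operation without touching the lactones or the silyl ether; the neutral catalyst avoids epimerising C20.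

Step 20
Reactants: 32 C13 silyl ether of the target amine
Product: 33 CNP0260919.4
Conditions: HF·pyridine, THF, 0 °C → rt
Reagents that add atoms: none
Why: Fluoride-mediated cleavage of the tertiary silyl ether under buffered, weakly acidic conditions that spare both lactones and the C20 centre.

## Compound list

1 | (1R,5S)-2-oxabicyclo[3.3.0]oct-6-en-3-one | C1[C@H]2OC(=O)C[C@H]2C=C1 | starting material
2 | potassium enolate of 1 | C1[C@H]2OC([O-])=C[C@H]2C=C1.[K+] | intermediate
3 | (1R,4R,5R)-4-hydroxy-2-oxabicyclo[3.3.0]oct-6-en-3-one (C13 hydroxyl exo) | C1[C@H]2OC(=O)[C@H](O)[C@H]2C=C1 | intermediate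
4 | (1R,4R,5S)-4-(tert-butyldimethylsilyloxy)-2-oxabicyclo[3.3.0]oct-6-en-3-one | C1[C@H]2OC(=O)[C@H](O[Si](C)(C)C(C)(C)C)[C@H]2C=C1 | intermediate
5 | lithium enolate of 4 | C1[C@H]2OC([O-])=C(O[Si](C)(C)C(C)(C)C)[C@H]2C=C1.[Li+] | intermediate
6 | (1R,4S,5S)-4-(tert-butyldimethylsilyloxy)-4-methyl-2-oxabicyclo[3.3.0]oct-6-en-3-one (methyl exo, silyloxy endo) | C1[C@H]2OC(=O)[C@@](C)(O[Si](C)(C)C(C)(C)C)[C@H]2C=C1 | intermediate
7 | C9a–C9 epoxide of 6, oxirane on the bottom face | C1[C@H]2OC(=O)[C@@](C)(O[Si](C)(C)C(C)(C)C)[C@H]2[C@@H]3O[C@@H]31 | intermediate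
8 | hydroxy selenide (C9 phenylselanyl on the top face, C9a hydroxyl on the bottom face) | O[C@@H]1[C@@H]([Se]c3ccccc3)C[C@H]2OC(=O)[C@@](C)(O[Si](C)(C)C(C)(C)C)[C@@H]12 | intermediate
9 | selenoxide of 8 (selenium configuration undefined) | O[C@@H]1[C@@H]([Se](=O)c3ccccc3)C[C@H]2OC(=O)[C@@](C)(O[Si](C)(C)C(C)(C)C)[C@@H]12 | intermediate
10 | allylic alcohol (C9a hydroxyl on the bottom face, C9=C10) | O[C@@H]1C=C[C@H]2OC(=O)[C@@](C)(O[Si](C)(C)C(C)(C)C)[C@@H]12 | intermediate
11 | enone (C9a ketone, C9=C10) on the cis-fused lactone | O=C1C=C[C@H]2OC(=O)[C@@](C)(O[Si](C)(C)C(C)(C)C)[C@@H]12 | intermediate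
12 | lithium enolate C9a(O−)=C9 with C10 ethyl trans to the C11 oxygen | CC[C@@H]1[C@H]2OC(=O)[C@@](C)(O[Si](C)(C)C(C)(C)C)[C@H]2C([O-])=C1.[Li+] | intermediate
13 | alkenyl triflate (C9a–OTf, C9a=C9; C10 ethyl trans to the C11 oxygen) | CC[C@@H]1[C@H]2OC(=O)[C@@](C)(O[Si](C)(C)C(C)(C)C)[C@H]2C(OS(=O)(=O)C(F)(F)F)=C1 | intermediate
14 | tert-butyl N-[(3S)-2-oxooxolan-3-yl]carbamate (N-Boc-L-homoserine lactone) | O=C1OCC[C@@H]1NC(=O)OC(C)(C)C | starting material
15 | tert-butyl N-[(3S)-2-hydroxyoxolan-3-yl]carbamate (anomer mixture) | OC1OCC[C@@H]1NC(=O)OC(C)(C)C | intermediate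
16 | ethyl 2-(bromomethyl)prop-2-enoate | C=C(CBr)C(=O)OCC | starting material
17 | [2-(ethoxycarbonyl)prop-2-enyl]zinc bromide | CCOC(=O)C(=C)C[Zn]Br | intermediate
18 | ethyl (4S,5S)-5-[(tert-butoxycarbonyl)amino]-4,7-dihydroxy-2-methylideneheptanoate | OCC[C@@H]([C@@H](O)CC(=C)C(=O)OCC)NC(=O)OC(C)(C)C | intermediate
19 | tert-butyl N-[(1S)-3-hydroxy-1-[(2S)-4-methylidene-5-oxooxolan-2-yl]propyl]carbamate | OCC[C@@H]([C@@H]1CC(=C)C(=O)O1)NC(=O)OC(C)(C)C | intermediate
20 | tert-butyl N-[(1S)-3-hydroxy-1-[(2S,4S)-4-methyl-5-oxooxolan-2-yl]propyl]carbamate | OCC[C@@H]([C@@H]1C[C@H](C)C(=O)O1)NC(=O)OC(C)(C)C | intermediate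
21 | tert-butyl N-[(1S)-3-iodo-1-[(2S,4S)-4-methyl-5-oxooxolan-2-yl]propyl]carbamate | ICC[C@@H]([C@@H]1C[C@H](C)C(=O)O1)NC(=O)OC(C)(C)C | intermediate
22 | alkylzinc iodide from 21 (zinc on C1) | I[Zn]CC[C@@H]([C@@H]1C[C@H](C)C(=O)O1)NC(=O)OC(C)(C)C | intermediate
23 | coupled N-Boc amine (C9a–C1 bond formed) | CC[C@@H]1[C@H]2OC(=O)[C@@](C)(O[Si](C)(C)C(C)(C)C)[C@H]2C(CC[C@@H]([C@@H]3C[C@H](C)C(=O)O3)NC(=O)OC(C)(C)C)=C1 | intermediate
24 | primary ammonium trifluoroacetate from 23 | CC[C@@H]1[C@H]2OC(=O)[C@@](C)(O[Si](C)(C)C(C)(C)C)[C@H]2C(CC[C@@H]([C@@H]3C[C@H](C)C(=O)O3)[NH3+])=C1.[O-]C(=O)C(F)(F)F | intermediate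
25 | maleic anhydride (furan-2,5-dione) | O=C1OC(=O)C=C1 | starting material
26 | (Z)-maleamic acid of the amine | CC[C@@H]1[C@H]2OC(=O)[C@@](C)(O[Si](C)(C)C(C)(C)C)[C@H]2C(CC[C@@H]([C@@H]3C[C@H](C)C(=O)O3)NC(=O)/C=C\C(=O)O)=C1 | intermediate
27 | maleimide tethered to the cyclopentene lactone (photoprecursor, C13 silyl ether) | CC[C@@H]1[C@H]2OC(=O)[C@@](C)(O[Si](C)(C)C(C)(C)C)[C@H]2C(CC[C@@H]([C@@H]3C[C@H](C)C(=O)O3)N3C(=O)C=CC3=O)=C1 | intermediate
28 | tetracyclic azepine-5,8-dione (C13 silyl ether) | CC[C@@H]1[C@H]2OC(=O)[C@@](C)(O[Si](C)(C)C(C)(C)C)[C@H]2[C@]23CC[C@@H]([C@@H]4C[C@H](C)C(=O)O4)N2C(=O)C=CC(=O)[C@H]13 | intermediate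
29 | saturated azepane-5,8-dione | CC[C@@H]1[C@H]2OC(=O)[C@@](C)(O[Si](C)(C)C(C)(C)C)[C@H]2[C@]23CC[C@@H]([C@@H]4C[C@H](C)C(=O)O4)N2C(=O)CCC(=O)[C@H]13 | intermediate
30 | C8 1,3-dithiolane | CC[C@@H]1[C@H]2OC(=O)[C@@](C)(O[Si](C)(C)C(C)(C)C)[C@H]2[C@]23CC[C@@H]([C@@H]4C[C@H](C)C(=O)O4)N2C(=O)CCC5(SCCS5)[C@H]13 | intermediate
31 | C5 thiolactam with C8 dithiolane | CC[C@@H]1[C@H]2OC(=O)[C@@](C)(O[Si](C)(C)C(C)(C)C)[C@H]2[C@]23CC[C@@H]([C@@H]4C[C@H](C)C(=O)O4)N2C(=S)CCC5(SCCS5)[C@H]13 | intermediate
32 | C13 tert-butyldimethylsilyl ether of the target | CC[C@@H]1[C@H]2OC(=O)[C@@](C)(O[Si](C)(C)C(C)(C)C)[C@H]2[C@]23CC[C@@H]([C@@H]4C[C@H](C)C(=O)O4)N2CCCC[C@H]13 | intermediate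
33 | CNP0260919.4 | CC[C@@H]1[C@H]2OC(=O)[C@@](C)(O)[C@H]2[C@]23CC[C@@H]([C@@H]4C[C@H](C)C(=O)O4)N2CCCC[C@H]13 | target

## Step count and risks

Total: 20 steps. Longest linear sequence: 16 steps (steps 1–7 and 12–20); the side-chain branch is 4 steps (8–11).

**Step 15 (key step).** What may go wrong: addition of the imide on the top face, or diversion of the excited imide into triplet [2+2] addition and secondary photolysis of the ene-dione product, because the bottom face carries the C10 ethyl group next to C9 and the unsubstituted maleimide chromophore crosses readily to the triplet. Fallback, from 24 back to 29: the ammonium salt 24 is condensed with 2,3-dichloromaleic anhydride (NaOAc, AcOH, 80 °C) to the 2,3-dichloromaleimide F1. Halogenated maleimides are the cleaner [5+2] chromophores, and irradiation under the same unsensitised conditions should give the 6,7-dichloroazepine-5,8-dione F2. Zn dust in AcOH then removes both chlorines and saturates C6=C7, rejoining the route at 29.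

**Step 7.** What may go wrong: reductive opening of the lactone by β-elimination of the C11 carboxylate from the trivalent copper intermediate, or equilibration of the enolate before sulfonylation followed by expulsion of the same carboxylate, since the enone is a γ-acyloxy enone. Fallback, from 11 back to 13: copper-catalysed addition of EtMgBr in the presence of Me3SiCl (CuBr·SMe2, THF, −78 °C) silylates the enolate as it forms and gives the trimethylsilyl enol ether F3, so that no free metal enolate is present. F3 is then converted into 13 with PhNTf2 and CsF in DME.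

**Step 5.** What may go wrong: slow or misdirected opening of the epoxide, because the selenolate must enter from the concave face, and ethanolysis of the lactone on heating. Fallback, from 6 back to 10: allylic oxidation of the C10 methylene of 6 (CrO3, 3,5-dimethylpyrazole, CH2Cl2, −20 °C) gives the C10 enone F4. Nucleophilic epoxidation (t-BuOOH, DBU) from the convex face gives the epoxy ketone F5, and Wharton transposition (N2H4·H2O, AcOH, MeOH) gives the allylic alcohol 10 with the same C9a configuration.

**Step 9.** What may go wrong: poor facial selectivity at C18, because chelation of zinc by a carbamate N–H in aqueous medium is weak. Fallback, from 14 back to 19: lactone 14 is opened to the hydroxy Weinreb amide F6 (MeNHOMe·HCl, AlMe3), silylated to the silyl ether F7 (t-BuMe2SiCl, imidazole) and reduced to the aldehyde F8 (LiAlH4, THF, 0 °C). Addition of ethyl 2-[(tributylstannyl)methyl]acrylate under MgBr2·OEt2 chelation (CH2Cl2, −78 °C), followed by lactonisation with TsOH, should give the syn lactone silyl ether F9 through a defined chelate and an open transition state. Desilylation with HF·pyridine returns 19.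

**Step 17.** What may go wrong: epimerisation of C9 by enolisation of the C8 ketone under the Lewis acid, since C8 and the C10 ethyl group are cis on adjacent carbons. Fallback, from 29 back to 32 (Barton–McCombie route, which never enolises the ketone): NaBH4 in MeOH at −20 °C gives the C8 alcohol F10. 1,1'-Thiocarbonyldiimidazole with DMAP gives the imidazolyl thiocarbonate F11, and Bu3SnH with AIBN in toluene at 90 °C gives the C8-methylene lactam F12. Lawesson's reagent gives the thiolactam F13, and Raney nickel reduces it to 32.

## Further compounds

F1 | step 15 | 2,3-dichloromaleimide analogue of 27 | CC[C@@H]1[C@H]2OC(=O)[C@@](C)(O[Si](C)(C)C(C)(C)C)[C@H]2C(CC[C@@H]([C@@H]3C[C@H](C)C(=O)O3)N3C(=O)C(Cl)=C(Cl)C3=O)=C1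
F2 | step 15 | 6,7-dichloroazepine-5,8-dione analogue of 28 | CC[C@@H]1[C@H]2OC(=O)[C@@](C)(O[Si](C)(C)C(C)(C)C)[C@H]2[C@]23CC[C@@H]([C@@H]4C[C@H](C)C(=O)O4)N2C(=O)C(Cl)=C(Cl)C(=O)[C@H]13
F3 | step 7 | trimethylsilyl enol ether (C9a–OSiMe3, C9a=C9; C10 ethyl) | CC[C@@H]1[C@H]2OC(=O)[C@@](C)(O[Si](C)(C)C(C)(C)C)[C@H]2C(O[Si](C)(C)C)=C1
F4 | step 5 | C10 enone (C10 ketone, C9=C9a) from 6 | O=C1[C@H]2OC(=O)[C@@](C)(O[Si](C)(C)C(C)(C)C)[C@H]2C=C1
F5 | step 5 | epoxy ketone (C10 ketone, C9–C9a oxirane on the bottom face) | O=C1[C@H]2OC(=O)[C@@](C)(O[Si](C)(C)C(C)(C)C)[C@H]2[C@@H]3O[C@@H]31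
F6 | step 9 | tert-butyl N-[(2S)-4-hydroxy-1-[methoxy(methyl)amino]-1-oxobutan-2-yl]carbamate | OCC[C@@H](C(=O)N(C)OC)NC(=O)OC(C)(C)C
F7 | step 9 | O-tert-butyldimethylsilyl ether of F6 | CC(C)(C)[Si](C)(C)OCC[C@@H](C(=O)N(C)OC)NC(=O)OC(C)(C)C
F8 | step 9 | tert-butyl N-[(2S)-4-(tert-butyldimethylsilyloxy)-1-oxobutan-2-yl]carbamate | CC(C)(C)[Si](C)(C)OCC[C@@H](C=O)NC(=O)OC(C)(C)C
F9 | step 9 | O-tert-butyldimethylsilyl ether of 19 | CC(C)(C)[Si](C)(C)OCC[C@@H]([C@@H]1CC(=C)C(=O)O1)NC(=O)OC(C)(C)C
F10 | step 17 | C8 alcohol from 29 (C8 configuration undefined) | CC[C@@H]1[C@H]2OC(=O)[C@@](C)(O[Si](C)(C)C(C)(C)C)[C@H]2[C@]23CC[C@@H]([C@@H]4C[C@H](C)C(=O)O4)N2C(=O)CCC(O)[C@H]13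
F11 | step 17 | C8 O-(imidazol-1-ylthiocarbonyl) derivative of F10 | CC[C@@H]1[C@H]2OC(=O)[C@@](C)(O[Si](C)(C)C(C)(C)C)[C@H]2[C@]23CC[C@@H]([C@@H]4C[C@H](C)C(=O)O4)N2C(=O)CCC(OC(=S)n5ccnc5)[C@H]13
F12 | step 17 | C8-methylene C5 lactam | CC[C@@H]1[C@H]2OC(=O)[C@@](C)(O[Si](C)(C)C(C)(C)C)[C@H]2[C@]23CC[C@@H]([C@@H]4C[C@H](C)C(=O)O4)N2C(=O)CCC[C@H]13
F13 | step 17 | C8-methylene C5 thiolactam | CC[C@@H]1[C@H]2OC(=O)[C@@](C)(O[Si](C)(C)C(C)(C)C)[C@H]2[C@]23CC[C@@H]([C@@H]4C[C@H](C)C(=O)O4)N2C(=S)CCC[C@H]13
A1 | alternative 1 | nine-membered (Z)-allylic lactone with C8 carbonyl, C9 methylene and pre-formed N-benzyl spiro-pyrrolidine | O=C1OC/C=C\[C@H]2OC(=O)[C@@](C)(O[Si](C)(C)C)[C@H]2[C@]2(C1)CC[C@@H](CO[Si](C)(C)C(C)(C)C)N2Cc1ccccc1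
A2 | alternative 1 | cis-2-vinylcyclopentanecarboxylic acid (C8 acid on C9, vinyl on C10) | OC(=O)[C@@H]1[C@H](C=C)[C@H]2OC(=O)[C@@](C)(O[Si](C)(C)C)[C@H]2[C@@]13CC[C@@H](CO[Si](C)(C)C(C)(C)C)N3Cc4ccccc4
A3 | alternative 2 | 3-ethyl-2-furylcarbinol with tethered N-benzyloxyamine (carbinol configuration undefined) | CCc1cc(CC[C@@H]([C@@H]2C[C@H](C)C(=O)O2)NOCc2ccccc2)oc1C(O)[C@@]1(C)COC(C)(C)O1
A4 | alternative 2 | 1-azaspiro[4.4]nonenone | CCC1=C[C@]2(CC[C@@H]([C@@H]3C[C@H](C)C(=O)O3)N2OCc4ccccc4)[C@H]([C@@]5(C)COC(C)(C)O5)C1=O
A5 | alternative 3 | C1=C9a enamine of the cyclohexane-fused skeleton (C12 bonded to C1) | CC[C@@H]1[C@H]2OC(=O)[C@@](C)(O)[C@H]2C2=C3[C@@H]1CCCCN3[C@@H](C2)[C@@H]1C[C@H](C)C(=O)O1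
A6 | alternative 3 | C1-oxo derivative of the target skeleton | CC[C@@H]1[C@H]2OC(=O)[C@@](C)(O)[C@H]2[C@]23C(=O)C[C@@H]([C@@H]4C[C@H](C)C(=O)O4)N2CCCC[C@H]13
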